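(All runs are calculated from invented constants; the scatter is artificial.)

The midnight and winter runs, with reagent charged at 130 mM and 200 mM, ended at 22.9% and 23.4% target, which is where you start.

| setting | midnight | winter | spring | flask |
|---|---|---|---|---|
| starting material | 37 mM | 37 mM | 37 mM | 37 mM |
| reagent | 130 mM | 200 mM | 92.5 mM | 92.5 mM |
| free catalyst | 27 µM | 27 µM | 14 µM | 27 µM |
| remark | run made earlier | run made earlier | run made earlier |  |

- midnight (time / min: target / %, starting material / %): 0.167: 0.6, 98.2; 0.500: 4.8, 94.2; 0.833: 8.4, 91.5; 1.33: 12.8, 86.7; 2.00: 19.1, 80.5; 2.50: 22.9, 76.7
- winter (time / min: target / %, starting material / %): 0.200: 2.1, 98.2; 0.333: 2.5, 97.4; 0.500: 5.8, 95.0; 0.833: 8.8, 91.2; 1.50: 14.4, 85.2; 2.50: 23.4, 75.6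
- spring (time / min: target / %, starting material / %): 0.500: 3.2, 97.1; 1.00: 4.9, 93.9; 1.50: 8.4, 92.8; 2.00: 10.0, 89.9; 2.50: 11.8, 88.0

(standard deviation of a reading: 0.5 percentage points)

* apparent order in reagent when 30% of the starting material are converted (percent change of the rate of making target for one percent more reagent charged)
* apparent order in free catalyst when 30% of the starting material are converted (percent change of the rate of making target for one percent more free catalyst charged)

- what may be going on: reagent + free catalyst -> catalyst intermediate A; starting material + catalyst intermediate A <-> catalyst intermediate B; catalyst intermediate B <-> catalyst intermediate C; catalyst intermediate C -> released group + catalyst intermediate D; catalyst intermediate D -> free catalyst + target; catalyst intermediate D -> spent catalyst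

Those two end readings give a logarithmic slope in reagent of 0.0501, which the scatter can't tell from zero, so you put the reagent order near zero. The spring run, at the reagent charge of the flask, makes 0.983 of their mean rate per catalyst charged. You therefore give the flask their mean rate to the end, 0.0926 min⁻¹ of the charge, which reaches 30% in about 3.24 min.

For the catalyst, take independent units that never die as the zero of the scale: the rate at a given conversion then follows the charge, and the order is 1, your lower bound. Now let each unit die at a loss rate, the fraction of working catalyst lost per minute whatever the charge. A larger charge reaches the conversion sooner and has lost less, so the order becomes 1 plus loss rate times time. The mean rate up to mid-run was 0.0961 min⁻¹, and its fall to the end gives a loss rate of 0.0675 min⁻¹. The scatter barely resolves this reading. It counts as an upper figure, since falling starting material also slows the rate yet is equal at equal conversion. Your bracket runs from 1 to 1.22, and no reading narrows it.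

The forecast gives 0.05 and 1.05, reasoning that “rate scales with catalyst”, so its catalyst order lies inside the bracket. The flask gives 0.0048 and 1.2, the latter at the top of the bracket.

    reagent + free catalyst → catalyst intermediate A (k = 6600 M⁻¹ s⁻¹)
    starting material + catalyst intermediate A ⇌ catalyst intermediate B (K = 1800 M⁻¹, k = 510 M⁻¹ s⁻¹)
    catalyst intermediate B ⇌ catalyst intermediate C (K = 2.00, k = 8.90 s⁻¹)
    catalyst intermediate C → released group + catalyst intermediate D (k = 10.0 s⁻¹)
    catalyst intermediate D → free catalyst + target (k = 10.0 s⁻¹)
    catalyst intermediate D → spent catalyst (k = 0.00430 s⁻¹)

Catalyst intermediate D goes on to free catalyst 2330 times faster than it goes off-cycle to spent catalyst, yet with 21.7% of the catalyst charged standing as catalyst intermediate D and 7.32% already spent at 1.25 min, the loss rate per working catalyst there is 0.0604 min⁻¹, against the 0.0675 min⁻¹ read from the runs. Carried to 13.5 min, the time of 85% conversion, the read loss rate gives 59.8% of the catalyst spent, and the flask holds 50.1%.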